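**Retrosynthetic overview**
- Target ⇐ removal of two MOM groups ⇐ one-pot double sigmatropic shift on a bis-O-prenyl flavone: 5-O-prenyl → C-8 prenyl (para-Claisen–Cope) and 4'-O-prenyl → C-5' 1,1-dimethylallyl (ortho-Claisen).
- Key disconnection C-2–C-1': a C-2-zincated chromone (a carbanion at an innately electrophilic, acyl-level β-enone carbon, i.e. a masked acyl anion) joined to the electrophilic ipso carbon of an aryl bromide.
- Chromone fragment ⇐ 5,7-dihydroxychromone ⇐ 2,4,6-trihydroxyacetophenone + orthoformate; aryl bromide fragment ⇐ 4-bromoresorcinol.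
- Ring order: rings A and B are bought; ring C (the pyranone) is closed first, onto ring A (step 1); ring B is attached last through the C-2–C-1' bond; no ring is formed afterwards.

Assumption: the SMILES has no stereocentre and no stereogenic double bond, so the target is achiral and is made exactly as drawn; no step has stereochemistry to set.

**Step 1**
Reactants: 1 2,4,6-trihydroxyacetophenone
Product: 3 5,7-dihydroxychromen-4-one, via 4-ethoxy-5,7-dihydroxychromenylium perchlorate 2 (not isolated)
Conditions: HC(OEt)3 (5 equiv), 70% aq HClO4 (1.5 equiv), rt, 12 h; then H2O, 90 °C, 30 min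
Reagents that add atoms: triethyl orthoformate CCOC(OCC)OCC; water O
Why: Orthoformate/perchloric acid chromone annulation: the diethoxycarbenium ion C-formylates the enolised methyl ketone, one of the two equivalent ortho-hydroxyls closes ring C as the 4-ethoxybenzopyrylium salt, and hot water hydrolyses this to the chromone, the symmetric ring leaving no regiochemical choice.

**Step 2**
Reactants: 3 5,7-dihydroxychromen-4-one
Product: 5 7-(methoxymethoxy)-5-(3-methylbut-2-enyloxy)chromen-4-one, via 5-hydroxy-7-(methoxymethoxy)chromen-4-one 4 (not isolated)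
Conditions: MOMCl (1.05 equiv), K2CO3 (3 equiv), DMF, 0 °C, 2 h; then prenyl bromide (1.5 equiv), 50 °C, 12 h
Reagents that add atoms: chloromethyl methyl ether COCCl; prenyl bromide (1-bromo-3-methylbut-2-ene) CC(C)=CCBr
Why: Two Williamson etherifications run in the order of phenol reactivity: the acidic, non-chelated 7-OH takes the MOM group at 0 °C, and the carbonyl-chelated 5-OH reacts only in the warmer prenyl bromide stage.

**Step 3**
Reactants: 6 4-bromoresorcinol (4-bromobenzene-1,3-diol)
Product: 7 2-bromo-5-(3-methylbut-2-enyloxy)phenol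
Conditions: prenyl bromide (1.0 equiv), K2CO3 (1.1 equiv), acetone, rt, 16 h; chromatography
Reagents that add atoms: prenyl bromide (1-bromo-3-methylbut-2-ene) CC(C)=CCBr
Why: Williamson mono-etherification in which the unhindered hydroxyl para to bromine is alkylated faster than the hydroxyl flanked by bromine, the minor regioisomer and bis-ether being removed by chromatography.

**Step 4**
Reactants: 7 2-bromo-5-(3-methylbut-2-enyloxy)phenol
Product: 8 1-bromo-2-(methoxymethoxy)-4-(3-methylbut-2-enyloxy)benzene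
Conditions: MOMCl (1.3 equiv), K2CO3 (2 equiv), DMF, 0 °C to rt
Reagents that add atoms: chloromethyl methyl ether COCCl
Why: Williamson-type O-alkylation of the remaining phenol, the MOM group masking the acidic OH for the organozinc coupling and later shielding C-3' in the Claisen step.

**Step 5 (key step)**
Reactants: 5 7-(methoxymethoxy)-5-(3-methylbut-2-enyloxy)chromen-4-one; 8 1-bromo-2-(methoxymethoxy)-4-(3-methylbut-2-enyloxy)benzene
Product: 10 7-(methoxymethoxy)-2-[2-(methoxymethoxy)-4-(3-methylbut-2-enyloxy)phenyl]-5-(3-methylbut-2-enyloxy)chromen-4-one, via chromon-2-ylzinc chloride·LiCl complex 9 (not isolated)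
Conditions: TMPZnCl·LiCl [(2,2,6,6-tetramethylpiperidin-1-yl)zinc chloride–lithium chloride] (1.2 equiv), THF, 25 °C, 1 h; then 8 (0.9 equiv), Pd(OAc)2 (3 mol %), SPhos (2-dicyclohexylphosphino-2',6'-dimethoxybiphenyl, 6 mol %), 50 °C, 12 h
Reagents that add atoms: none
Why: Deprotonative zincation followed by Negishi cross-coupling: C-2 of the chromone, normally an electrophilic acyl-level β-enone carbon, carries the most acidic ring C–H (α to the ring oxygen) and is converted by the hindered, magnesium-free zinc amide into an α-oxyvinyl/β-acylvinyl carbanion (a masked acyl anion), which zerovalent palladium/SPhos catalysis joins to the likewise electrophilic ipso carbon of the aryl bromide while the ketone, acetals and prenyl ethers are tolerated by the organozinc.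

**Step 6**
Reactants: 10 7-(methoxymethoxy)-2-[2-(methoxymethoxy)-4-(3-methylbut-2-enyloxy)phenyl]-5-(3-methylbut-2-enyloxy)chromen-4-one
Product: 12 5-hydroxy-2-[4-hydroxy-2-(methoxymethoxy)-5-(2-methylbut-3-en-2-yl)phenyl]-7-(methoxymethoxy)-8-(3-methylbut-2-enyl)chromen-4-one, via ring A rearranged 8-prenyl-5-hydroxyflavone 11 (not isolated)
Conditions: Eu(fod)3 [europium tris(6,6,7,7,8,8,8-heptafluoro-2,2-dimethyloctane-3,5-dionate)] (10 mol %), NaHCO3, 1,2-dichlorobenzene, 85 °C, 24 h; then 175 °C, 4 h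
Reagents that add atoms: none
Why: Tandem sigmatropic cascade: trivalent europium chelated between the 4-carbonyl and the 5-oxygen triggers Claisen shift of the 5-O-prenyl group to C-6 and Cope shift on to C-8 (para-Claisen–Cope, normal prenyl group) at 85 °C, and at 175 °C the 4'-O-prenyl ether undergoes ortho-Claisen rearrangement with allylic inversion to the open C-5' (C-3' is crowded between two oxygens, C-1' is substituted) to give the 1,1-dimethylallyl group.

**Step 7**
Reactants: 12 5-hydroxy-2-[4-hydroxy-2-(methoxymethoxy)-5-(2-methylbut-3-en-2-yl)phenyl]-7-(methoxymethoxy)-8-(3-methylbut-2-enyl)chromen-4-one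
Product: 13 2-[2,4-dihydroxy-5-(2-methylbut-3-en-2-yl)phenyl]-5,7-dihydroxy-8-(3-methylbut-2-enyl)chromen-4-one (CNP0315714.0)
Conditions: 3 M aq HCl, MeOH, 45 °C, 2 h
Reagents that add atoms: none
Why: Acid-catalysed acetal solvolysis (MOM removal) in methanol under dilute acid and mild heat, conditions under which prenyl and 1,1-dimethylallyl groups ortho to phenols should not cyclise or hydrate appreciably.

**Compound list**
1 | 2,4,6-trihydroxyacetophenone | CC(=O)c1c(O)cc(O)cc1O | starting material
2 | 4-ethoxy-5,7-dihydroxychromenylium perchlorate | CCOc1cc[o+]c2cc(O)cc(O)c12.[O-]Cl(=O)(=O)=O | intermediate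
3 | 5,7-dihydroxychromen-4-one | O=c1ccoc2cc(O)cc(O)c12 | intermediate
4 | 5-hydroxy-7-(methoxymethoxy)chromen-4-one | COCOc1cc(O)c2c(c1)occc2=O | intermediate
5 | 7-(methoxymethoxy)-5-(3-methylbut-2-enyloxy)chromen-4-one | COCOc1cc(OCC=C(C)C)c2c(c1)occc2=O | intermediate
6 | 4-bromoresorcinol (4-bromobenzene-1,3-diol) | Oc1ccc(Br)c(O)c1 | starting material
7 | 2-bromo-5-(3-methylbut-2-enyloxy)phenol | CC(C)=CCOc1ccc(Br)c(O)c1 | intermediate
8 | 1-bromo-2-(methoxymethoxy)-4-(3-methylbut-2-enyloxy)benzene | CC(C)=CCOc1ccc(Br)c(OCOC)c1 | intermediate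
9 | [7-(methoxymethoxy)-5-(3-methylbut-2-enyloxy)-4-oxochromen-2-yl]zinc chloride–lithium chloride complex | COCOc1cc(OCC=C(C)C)c2c(c1)oc([Zn]Cl)cc2=O.[Li+].[Cl-] | intermediate
10 | 7-(methoxymethoxy)-2-[2-(methoxymethoxy)-4-(3-methylbut-2-enyloxy)phenyl]-5-(3-methylbut-2-enyloxy)chromen-4-one | COCOc1cc(OCC=C(C)C)c2c(c1)oc(-c1ccc(OCC=C(C)C)cc1OCOC)cc2=O | intermediate
11 | 5-hydroxy-7-(methoxymethoxy)-2-[2-(methoxymethoxy)-4-(3-methylbut-2-enyloxy)phenyl]-8-(3-methylbut-2-enyl)chromen-4-one | COCOc1cc(O)c2c(c1CC=C(C)C)oc(-c1ccc(OCC=C(C)C)cc1OCOC)cc2=O | intermediate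
12 | 5-hydroxy-2-[4-hydroxy-2-(methoxymethoxy)-5-(2-methylbut-3-en-2-yl)phenyl]-7-(methoxymethoxy)-8-(3-methylbut-2-enyl)chromen-4-one | COCOc1cc(O)c2c(c1CC=C(C)C)oc(-c1cc(C(C)(C)C=C)c(O)cc1OCOC)cc2=O | intermediate
13 | 2-[2,4-dihydroxy-5-(2-methylbut-3-en-2-yl)phenyl]-5,7-dihydroxy-8-(3-methylbut-2-enyl)chromen-4-one | C=CC(C)(C)c1cc(-c2cc(=O)c3c(O)cc(O)c(CC=C(C)C)c3o2)c(O)cc1O | target

**Step count and risks**
Total steps: 7. Longest linear sequence: 5 steps (steps 1, 2, 5, 6, 7); steps 3 and 4 form the side branch.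

Step 6 (double rearrangement) is the most likely to fail. Ring A may stop at the 6-(1,1-dimethylallyl) stage. The ring B shift may be slow, may give some C-3' isomer, or the new ortho-allylphenol may cyclise at 175 °C. The fallback moves the ring B rearrangement to the small fragment and sets out from 8. Heating 8 alone (N,N-diethylaniline, 190 °C) gives 4-bromo-5-(methoxymethoxy)-2-(2-methylbut-3-en-2-yl)phenol F1, from which regioisomers are easily separated. MOMCl/K2CO3 then gives 1-bromo-2,4-bis(methoxymethoxy)-5-(2-methylbut-3-en-2-yl)benzene F2. Coupling F2 with zinc reagent 9 (made from 5 as in step 5) gives 2-[2,4-bis(methoxymethoxy)-5-(2-methylbut-3-en-2-yl)phenyl]-7-(methoxymethoxy)-5-(3-methylbut-2-enyloxy)chromen-4-one F3. Only the ring A para-Claisen–Cope shift is then needed (Eu(fod)3, NaHCO3, chlorobenzene, 85 °C), giving 2-[2,4-bis(methoxymethoxy)-5-(2-methylbut-3-en-2-yl)phenyl]-5-hydroxy-7-(methoxymethoxy)-8-(3-methylbut-2-enyl)chromen-4-one F4. HCl/MeOH on F4 gives 13, where the fallback rejoins the route.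

Step 5 (zincation/Negishi coupling) is the second risk. The electron-rich, ortho-substituted bromide 8 adds slowly to zerovalent palladium, which could instead ionise a prenyl aryl ether, and some zincation could occur away from C-2. The fallback swaps the roles of the partners and sets out from 9 and 8. Quenching zinc reagent 9 with I2 gives 2-iodo-7-(methoxymethoxy)-5-(3-methylbut-2-enyloxy)chromen-4-one F5, which also proves the site of metalation. Bromine–lithium exchange on 8 (n-BuLi, THF, −78 °C) and trapping with 2-isopropoxy-4,4,5,5-tetramethyl-1,3,2-dioxaborolane gives 2-[2-(methoxymethoxy)-4-(3-methylbut-2-enyloxy)phenyl]-4,4,5,5-tetramethyl-1,3,2-dioxaborolane F6. Suzuki–Miyaura coupling of the fast-reacting iodide F5 with F6 (Pd(OAc)2, SPhos, K3PO4, THF/H2O, 40 °C) gives 10, where the fallback rejoins the route.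

Step 3 (selective mono-prenylation) is the third risk. The more acidic hydroxyl next to bromine may compete, giving the wrong regioisomer and bis-ether. The fallback fixes the regiochemistry by steric silylation and sets out from 6. TBSCl (1.0 equiv) and imidazole at −20 °C silylate the unhindered hydroxyl to give 2-bromo-5-(tert-butyldimethylsilyloxy)phenol F7. MOMCl/K2CO3 caps the hindered hydroxyl to give tert-butyl[4-bromo-3-(methoxymethoxy)phenoxy]dimethylsilane F8. Tetrabutylammonium fluoride then frees 4-bromo-3-(methoxymethoxy)phenol F9. Prenyl bromide/K2CO3 converts F9 into 8, where the fallback rejoins the route (7 is bypassed).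

**Further compounds**
F1 | step 6 | 4-bromo-5-(methoxymethoxy)-2-(2-methylbut-3-en-2-yl)phenol | Oc1cc(OCOC)c(Br)cc1C(C)(C)C=C
F2 | step 6 | 1-bromo-2,4-bis(methoxymethoxy)-5-(2-methylbut-3-en-2-yl)benzene | COCOc1cc(OCOC)c(Br)cc1C(C)(C)C=C
F3 | step 6 | 2-[2,4-bis(methoxymethoxy)-5-(2-methylbut-3-en-2-yl)phenyl]-7-(methoxymethoxy)-5-(3-methylbut-2-enyloxy)chromen-4-one | COCOc1cc(OCC=C(C)C)c2c(c1)oc(-c1cc(C(C)(C)C=C)c(OCOC)cc1OCOC)cc2=O
F4 | step 6 | 2-[2,4-bis(methoxymethoxy)-5-(2-methylbut-3-en-2-yl)phenyl]-5-hydroxy-7-(methoxymethoxy)-8-(3-methylbut-2-enyl)chromen-4-one | COCOc1cc(O)c2c(c1CC=C(C)C)oc(-c1cc(C(C)(C)C=C)c(OCOC)cc1OCOC)cc2=O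
F5 | step 5 | 2-iodo-7-(methoxymethoxy)-5-(3-methylbut-2-enyloxy)chromen-4-one | COCOc1cc(OCC=C(C)C)c2c(c1)oc(I)cc2=O
F6 | step 5 | 2-[2-(methoxymethoxy)-4-(3-methylbut-2-enyloxy)phenyl]-4,4,5,5-tetramethyl-1,3,2-dioxaborolane | CC(C)=CCOc1ccc(B2OC(C)(C)C(C)(C)O2)c(OCOC)c1
F7 | step 3 | 2-bromo-5-(tert-butyldimethylsilyloxy)phenol | CC(C)(C)[Si](C)(C)Oc1ccc(Br)c(O)c1
F8 | step 3 | tert-butyl[4-bromo-3-(methoxymethoxy)phenoxy]dimethylsilane | COCOc1cc(O[Si](C)(C)C(C)(C)C)ccc1Br
F9 | step 3 | 4-bromo-3-(methoxymethoxy)phenol | COCOc1cc(O)ccc1Br
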